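The leftover came first. At the last reading of the violet run, the Z charged minus the L made left 0.540 M, yet L, which had averaged 0.00543 M min⁻¹ up to 28 min, rose at 1.92 × 10⁻⁴ M min⁻¹ between 110 min and 170 min, slower than that early average. Reckoned by L made, c(Z) stood at 67.5% of its charge and c(Q) at 59.4%, but the late rate stood at 3.53% of the early average. So I read the leftover as Z lost by a side path, not as Z still waiting.

| flask | Z | Q | time |
|---|---|---|---|
| violet | 0.800 M | 0.640 M |  |
| amber | 0.400 M | 0.240 M |  |
| grey | 0.800 M | 0.960 M |  |
| red | 0.800 M | 0.640 M | 1000 min |

| run | time / min | [L] / M |
|---|---|---|
| violet run | 28 | 0.1521 |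
| violet run | 57 | 0.2058 |
| violet run | 85 | 0.2347 |
| violet run | 110 | 0.2481 |
| violet run | 140 | 0.2534 |
| violet run | 170 | 0.2596 |
| amber run | 28 | 0.0198 |
| amber run | 57 | 0.0326 |
| amber run | 85 | 0.0344 |
| amber run | 110 | 0.0449 |
| amber run | 140 | 0.0417 |
| amber run | 170 | 0.0441 |
| grey run | 28 | 0.2564 |
| grey run | 57 | 0.3388 |
| grey run | 85 | 0.3662 |
| grey run | 110 | 0.3825 |
| grey run | 140 | 0.3929 |
| grey run | 170 | 0.4002 |

(each reading ± 0.002 M)

- Overall: Z + Q -> L.
- Constant volume, constant temperature.
- "The second partner" is Q.
- An order is taken over about fifteen percent of the charge, up and down.

* the exponent of [Q] in the starting rate at the charge of the violet run (at the point where two percent of the Z have become L)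
* the exponent of [Z] in the starting rate at the charge of the violet run (at the point where two percent of the Z have become L) (one fixed amount of L, the same in the runs compared)
* L in the red run at 1000 min, as a share of the Z charged

I therefore treated Z as facing a fork and carried one quantity, the split odds (a selectivity factor): L at the last reading over the Z charged that did not become L. The violet run gave 0.480 and the grey run 1.00. Assuming the same side path in both flasks, which have equal Z charges, the ratio of the odds is the ratio of the rates to L, so the exponent of Q came to 1.81.

My second way used the readings at 28 min, whose grey-to-violet ratio gave 1.29. The two ways parted. By that time the grey run had reached 64.1% of its last reading and the violet run 58.6%, so the grey average held more of the slowed stretch, and this second way read low. I kept the odds. The red run has the charge of the violet run, so, taking the violet odds as final, I reckoned a share of 32.5% for the red run.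

The forecast, reading “a reaction that dies”, gave 1.4 for Q, 1 for Z and 33% for the red run. My exponent of Q stood higher, and my share lower.

The simulation gave 1.8 for Q, 1.1 for Z and 33.3% for the red run.

    Z + Q → L (0.004974 L mol⁻¹ min⁻¹)
    Z + 2 Q → L + Q (0.02010 L² mol⁻² min⁻¹)
    Z → Dz (0.01110 min⁻¹)
    Q → Xi (0.002544 min⁻¹)

That share means split odds of 0.499 in the red run, beside the 0.480 read at the last reading of the violet run. Where equal L had been made, the rate of the grey run stood at 2.1 times that of the violet run. Multiplying gives grey odds of 1.05, a share of 51.2%, just past half of the Z charged, and the grey run reached half at 187 min.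

(The readings come from a simulation on assumed constants; the scatter is artificial.)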